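A unit of target formed in the reaction phase can go four ways, and this reckoning follows that unit through the flask below.

    reagent in the reaction phase ⇌ reagent in the second phase, rate k1*([reagent in the reaction phase] - [reagent in the second phase]/K1) per volume of the first phase (K1 = 0.39, k1 = 0.0057 s⁻¹)
    substrate + reagent in the reaction phase → target (k2 = 0.068 M⁻¹ s⁻¹)
    target ⇌ product in the second phase, rate k3*([target] - [product in the second phase]/K3) per volume of the first phase (K3 = 8.1, k3 = 0.0037 s⁻¹)
    target → decomposed product (k4 = 0.0040 s⁻¹)
    target ⇌ isomer of the product (K5 = 1.3, k5 = 0.0029 s⁻¹)
    reagent in the reaction phase + target → over-reaction product (k6 = 0.60 M⁻¹ s⁻¹)
    reagent in the reaction phase + protic impurity → quenched reagent (k7 = 19 M⁻¹ s⁻¹)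

substrate 0.050 M; reagent in the second phase 0.125 M; protic impurity 2.50 mM; time 8.0 min; volume of the second phase over the first 1.0

1. how much target and product in the second phase together there is at 8.0 min, in percent of the substrate charged
2. the change that raises the amount of target and product in the second phase together at 8.0 min, in percent of the substrate charged most ("none" if none brings more than 2 percentage points) (Friday's / Sunday's / Tuesday's / none)
3. amount of target and product in the second phase together at 8.0 min, in percent of the substrate charged, after Tuesday's

- amounts and yields of target count product in the second phase too
- in the second phase: reagent in the second phase, product in the second phase; everything else is in the first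
- charges count per volume of the first phase; a concentration in a rate is the amount of a species over the volume of its own phase; every rate counts per litre of the first phase
- run time (flask): 8.0 min

Reagent comes first. Its transfer relaxes in 0.820 min, shorter than the run, so the reckoning lets free reagent follow its partition ratio. Full over-reaction spends two reagent per substrate, so the reckoning takes the midpoint: the reagent charge less the protic impurity and one substrate charge. That leaves 1.04 substrate charges of reagent in the reaction phase. Over-reaction then acts as a pseudo-first-order drain on target of 1.88 min⁻¹, faster than decomposition, isomerisation and transfer together. Step 3's coefficient over the sum of these four rates, 2.51 min⁻¹, gives 8.83%. This is the shelter share, the part of each unit of target that reaches the second phase before another step takes it.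

At that reagent level, the reckoning has 81.8% of the substrate consumed in the run and applies the share to that part, and target still in the reaction phase adds 1.54%. So the reckoning gives 8.76%. Friday's raises the share to 16.2%. Sunday's lowers it to 3.86%. Step 1's coefficient does not enter the share, and the reckoning gives 8.76% after Tuesday's. The choice is Friday's.

The forecast stood at 8.2%, chose Friday's and put Tuesday's at 8%, and it said “Sunday's lowers the yield, because more reagent means more over-reaction”.

The flask gives 8.47%, and Friday's gains the most, 4.2 percentage points, while Tuesday's ends at 8.10%. At 8.00 min this flask holds 6.35% as product in the second phase with 21.7% of the substrate left, a reading of 8.11% of the substrate consumed, against a shelter share of 8.83%. On Sunday's flask the share drops by 5 points, and that flask ends 4 points lower.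

The numbers are made up; what happens was integrated by code.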